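The constants were chosen freely.

Start from the leftover: starting material that escapes quenching by the protic impurity goes on to react, and at the start of larch the forward step to target takes it 36 times as fast as quenching does.

| setting | birch | larch | oak |
|---|---|---|---|
| starting material | 26 mM (fed, over 16.0 min) | 26 mM | 26 mM |
| protic impurity | 5.20 mM | 5.20 mM | 5.20 mM |
| time | 20 min | 20 min |  |
| remark | a stirred flask in which starting material is dosed at a steady rate over 16.0 min without added volume, worked up at 20 min | everything together in a closed stirred flask, run for 20 min | a single well-mixed tank run continuously and read at steady state, 20 min in it on average |

    starting material + protic impurity → quenched substrate (k1 = 3.8 /M/min)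
    target → over-reaction product (k2 = 0.037 /min)
    target ⇌ isomer of the product (K3 = 0.45, k3 = 0.069 /min)
    starting material ⇌ dormant form (K4 = 0.61, k4 = 0.045 /min)
    isomer of the product ⇌ starting material (k5 = 0.18 /min)
    starting material ⇌ target (K6 = 10, k6 = 0.72 /min)

- the stated concentrations are those of everything mixed, before any reaction; amounts are the same in each set-up
- the feed brings no volume worth counting
- run time (birch): 20 min

1. the set-up with the highest share of target in all that became target or isomer of the product or over-reaction product, at the outlet or at the end ("none" if the first two lie within 2 percentage points) (birch / larch / oak / none)
2. share of target in all that became target or isomer of the product or over-reaction product, at the outlet or at the end, birch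
3. share of target in all that became target or isomer of the product or over-reaction product, at the outlet or at the end, larch
4. share of target in all that became target or isomer of the product or over-reaction product, at the outlet or at the end, oak

- Because that ratio is so large, you may set quenching aside and reckon in fractions of the charge.
- Treat starting material, target, isomer of the product and dormant form as one pool in pre-equilibrium. The equilibrium constants then put 62.1% of the pool in target, and 9.99% in starting material and dormant form together.
- The pool drains through target, and the step from target is first order in target's fraction of the pool. So I reckon the loss as first order, with constant 0.0230 /min and half-life 30.2 min.
- In larch, the relaxation half-lives of the reversible steps, each taken both ways together, run from 0.700 min to 5.84 min. That is shorter than the drain's half-life, so the pool picture is fair.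
- Larch has N = 0.459, where N, the drain number, is the drain constant times the mean age of the material in the flask. It tells you how many e-foldings of loss the pool has suffered.
- A batch keeps e to the minus N of its pool. Target is 62.1% of that, and with quenching set aside the share divides it by the charge less the starting material and dormant form still present. My figure for larch is 41.9%.
- In birch, steady dosing gives a mean age of 12.0 min at work-up, younger than larch. So N is 0.276, and I get 51.0%.
- Oak has larch's N, but a tank keeps the inverse of 1 plus N, which is 0.685, giving 45.7%. Is one number enough here? The tank mixes fresh feed with old material, so I hold this figure loosely. I still commit to birch, ahead of oak by 5.3 percentage points, against a margin of 2 points.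
- The forecast names birch, with 50.5% for birch, 42% for larch and 43% for oak, on the ground that “Younger material has had less time to over-react”. My order matches it, but on oak I differ, 45.7% against its 43%.
- The simulation gives birch as best: birch 50.6%, larch 42.2%, oak 43.0%.
- Larch's 0.459 gave 41.9% against 42.2%, while oak, from the same number, gave 45.7% against 43.0%, a gap of 2.7 points. Now leave larch until 80 min, with all amounts held. N grows to 1.84, the pool keeps 15.9% of itself, and the same division gives 10.0%. That flask reads 10.3%, with target at 9.62% of the charge.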